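**Plan**

- Numbering used here: the core is read as an octahydroindene (C1–C7a). The C7a carboxyl is lactonized onto the C4 oxygen, C7 carries Br, and C3 carries the CH2–cyclohexanol arm (ring A).
- Retrosynthesis: (i) both secondary C–Br bonds go back to alkenyl bromides; (ii) lactone C–O; (iii) C4–C5 and C3a–C7a together (intramolecular Diels–Alder); (iv) ring A C–C bond and spiro C–O bond (epoxide-initiated cyclization); (v) the C3–CH2 bond (Evans alkylation).
- Enabling feature: in the cyclohexane C3a–C4–C5–C6–C7–C7a, C7 (Br) sits next to the quaternary, carboxyl-bearing C7a. C5=C6–C7(OTf)=C7a is therefore a β-triflyloxy-dienoate, C3a=C4(Me)(OSi) is an enol ether, and the two are already joined through C1–C2–C3, i.e. a 1,3,8-nonatriene.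
- Forward ring order: ring A (with a temporary spirolactone), then cyclopentane and cyclohexene in one cycloaddition, then the γ-lactone, then the two CHBr centres.
- Stereochemistry: C3 comes from the oxazolidinone alkylation. The ring A carbinol is relayed from a Shi epoxide through a chair transition state. C3a, C4 and C7a come from the cycloaddition (E-diene, Z-enol ether, anti transition state enforced by the C7 triflate, A(1,3) control from C3). Both CHBr centres come from radical (HAT) hydrogenation with axial hydrogen delivery.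

Key step: step 18

Assumption: the D-fructose-derived Shi ketone is taken to give the (R)-epoxide of the 2-methylalk-2-ene terminus, as it does for other trisubstituted alkenes; the phosphonium salt 20 is prepared (step 11) rather than bought.

**Route**

Step 1
Reactants: 1 5-bromo-2-methylpent-2-ene; 2 prop-2-yn-1-ol
Product: 4 6-methyl-2-methylidenehept-5-en-1-ol, via (4-methylpent-3-en-1-yl)magnesium bromide 3 (not isolated)
Conditions: Mg, THF; then 2 (0.4 equiv), CuI (10 mol%), Et2O/THF, −10 °C → rt; H2O/NH4Cl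
Reagents that add atoms: none
Why: Copper-catalysed anti-carbomagnesiation of the propargylic alkoxide places the alkyl group on the internal alkyne carbon and should give the 2-substituted allylic alcohol after protonolysis; no stereocentre is formed.

Step 2
Reactants: 4 6-methyl-2-methylidenehept-5-en-1-ol
Product: 5 2-{2-[(2R)-3,3-dimethyloxiran-2-yl]ethyl}prop-2-en-1-ol
Conditions: D-fructose-derived Shi ketone (0.3 equiv), Oxone, K2CO3, Bu4NHSO4, MeCN–DMM/aq. buffer (pH 10.5), 0 °C
Reagents that add atoms: Oxone (potassium peroxymonosulfate) [K+].[O-]S(=O)(=O)OO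
Why: Shi epoxidation should select the electron-rich trisubstituted alkene over the 1,1-disubstituted allylic one, and the spiro transition state of the chiral dioxirane sets the (R)-epoxide.

Step 3
Reactants: 5 2-{2-[(2R)-3,3-dimethyloxiran-2-yl]ethyl}prop-2-en-1-ol
Product: 7 (3R)-3-[3-(bromomethyl)but-3-en-1-yl]-2,2-dimethyloxirane, via allylic mesylate 6 (not isolated)
Conditions: MsCl, Et3N, CH2Cl2, −40 °C; then LiBr, THF, 0 °C
Reagents that add atoms: methanesulfonyl chloride CS(=O)(=O)Cl (atoms stay only in 6); lithium bromide [Li+].[Br-]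
Why: Mesylation followed by SN2 displacement with bromide at the primary allylic carbon should leave the trisubstituted epoxide untouched at 0 °C.

Step 4
Reactants: 8 (4R)-4-benzyl-1,3-oxazolidin-2-one; 9 6-methoxy-6-oxohexanoic acid
Product: 11 methyl 6-[(4R)-4-benzyl-2-oxo-1,3-oxazolidin-3-yl]-6-oxohexanoate, via mixed pivalic anhydride 10 (not isolated)
Conditions: PivCl, Et3N, THF, −20 °C; then 8, LiCl, rt
Reagents that add atoms: pivaloyl chloride CC(C)(C)C(=O)Cl (atoms stay only in 10)
Why: N-acylation of the oxazolidinone through the mixed anhydride is a standard way to install the Evans auxiliary; the methyl ester is inert.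

Step 5
Reactants: 11 methyl 6-[(4R)-4-benzyl-2-oxo-1,3-oxazolidin-3-yl]-6-oxohexanoate; 7 (3R)-3-[3-(bromomethyl)but-3-en-1-yl]-2,2-dimethyloxirane
Product: 12 methyl (5S)-5-[(4R)-4-benzyl-2-oxo-1,3-oxazolidine-3-carbonyl]-9-[(2R)-3,3-dimethyloxiran-2-yl]-7-methylidenenonanoate
Conditions: NaHMDS, THF, −78 °C; then 7, −78 → −30 °C
Reagents that add atoms: none
Why: Evans alkylation: the chelated (Z)-sodium enolate of the imide (more acidic than the remote ester) is attacked by the allylic bromide on the face opposite the benzyl group, which sets the (S)-centre that becomes C3.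

Step 6
Reactants: 12 (alkylated imide)
Product: 13 (2S)-2-{4-[(2R)-3,3-dimethyloxiran-2-yl]-2-methylidenebutyl}-6-methoxy-6-oxohexanoic acid
Conditions: LiOH, H2O2, THF/H2O, 0 °C; then Na2SO3; 1 M HCl (pH 4)
Reagents that add atoms: hydrogen peroxide OO
Why: Hydroperoxide attacks the exocyclic imide carbonyl selectively, so the auxiliary is released while the methyl ester, the epoxide and the α-centre should survive at 0 °C.

Step 7
Reactants: 13 (epoxy acid)
Product: 14 methyl 4-[(3S,5S,8R)-8-hydroxy-7,7-dimethyl-2-oxo-1-oxaspiro[4.5]decan-3-yl]butanoate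
Conditions: BF3·OEt2, CH2Cl2, −78 → −30 °C
Reagents that add atoms: none
Why: Epoxide-initiated cation–olefin cyclization (6-endo, Markovnikov attack by the 1,1-disubstituted alkene) terminated by the carboxylic acid; the chair transition state with anti addition across the alkene places C8–OH and the spiro C5–O both equatorial (trans), so the epoxide configuration is relayed to the spiro carbinol.

Step 8
Reactants: 14 (hydroxy spirolactone)
Product: 15 methyl 4-[(3S,5S)-7,7-dimethyl-2,8-dioxo-1-oxaspiro[4.5]decan-3-yl]butanoate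
Conditions: Dess–Martin periodinane, NaHCO3, CH2Cl2, rt
Reagents that add atoms: none
Why: Dess–Martin oxidation of the hindered secondary alcohol removes the relay stereocentre now that the spiro centre is fixed.

Step 9
Reactants: 15 (keto spirolactone)
Product: 16 methyl 4-[(3S,5R)-8-bromo-7,7-dimethyl-2-oxo-1-oxaspiro[4.5]dec-8-en-3-yl]butanoate (same geometry at C5 as 15; the descriptor changes with the ring bromide)
Conditions: P(OPh)3, Br2, Et3N, CH2Cl2, −60 °C → reflux
Reagents that add atoms: bromine BrBr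
Why: Conversion of a ketone into the alkenyl bromide with a halophosphorane; the ketone has only one enolizable side (the other is the CMe2 carbon), so the C8=C9 regiochemistry is fixed.

Step 10
Reactants: 16 (bromoalkene spirolactone)
Product: 17 methyl 4-[(3S,5R)-8-bromo-2-hydroxy-7,7-dimethyl-1-oxaspiro[4.5]dec-8-en-3-yl]butanoate (lactol, anomers)
Conditions: disiamylborane (from BH3·THF and 2-methylbut-2-ene), THF, 0 °C → rt; then H2O2, pH 7 buffer
Reagents that add atoms: none
Why: Disiamylborane reduces γ-lactones to lactols but leaves acyclic esters alone, and the hindered, electron-poor bromoalkene should not be hydroborated.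

Step 11
Reactants: 18 triphenylphosphane; 19 1-chloro-1-ethoxyethane
Product: 20 (1-ethoxyethyl)triphenylphosphonium chloride
Conditions: PhMe, 0 °C → rt
Reagents that add atoms: none
Why: Quaternization of the phosphane by the α-chloro ether gives the α-alkoxyalkyl phosphonium salt.

Step 12
Reactants: 17 (lactol); 20 (1-ethoxyethyl)triphenylphosphonium chloride
Product: 21 methyl (5S)-5-{[(1R)-4-bromo-1-hydroxy-5,5-dimethylcyclohex-3-en-1-yl]methyl}-7-ethoxyoct-6-enoate (E/Z mixture)
Conditions: 20 (3 equiv), KHMDS, THF, −78 → 0 °C; then 17, 0 °C → rt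
Reagents that add atoms: none
Why: Wittig olefination of the hydroxy-aldehyde form of the lactol with the α-alkoxy ylide gives an enol ether (a base-stable masked methyl ketone) and frees the tertiary alcohol; the enol ether geometry is irrelevant because it is hydrolysed in step 15.

Step 13
Reactants: 21 (enol ether alcohol)
Product: 22 methyl (5S)-5-{[(1R)-4-bromo-5,5-dimethyl-1-(triethylsilyloxy)cyclohex-3-en-1-yl]methyl}-7-ethoxyoct-6-enoate
Conditions: TESOTf, 2,6-lutidine, CH2Cl2, −78 → 0 °C
Reagents that add atoms: triethylsilyl trifluoromethanesulfonate CC[Si](CC)(CC)OS(=O)(=O)C(F)(F)F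
Why: Silylation of the hindered tertiary alcohol prevents hemiketal or cyclic enol ether formation once the 1,5-related methyl ketone is unveiled.

Step 14
Reactants: 22 (TES ether ester); 23 prop-2-enal
Product: 24 methyl (5S)-5-{[(1R)-4-bromo-5,5-dimethyl-1-(triethylsilyloxy)cyclohex-3-en-1-yl]methyl}-7-ethoxy-2-(1-hydroxyprop-2-en-1-yl)oct-6-enoate (diastereomer mixture)
Conditions: LDA, THF, −78 °C; then 23, −78 °C; aq NH4Cl
Reagents that add atoms: none
Why: Aldol addition of the ester lithium enolate to acrolein proceeds 1,2 at −78 °C; the two new stereocentres are removed in steps 15 and 16.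

Step 15
Reactants: 24 (aldol adduct)
Product: 26 methyl (5S)-5-{[(1R)-4-bromo-5,5-dimethyl-1-(triethylsilyloxy)cyclohex-3-en-1-yl]methyl}-7-oxo-2-(prop-2-enoyl)octanoate, via vinyl β-keto ester enol ether 25 (not isolated)
Conditions: Dess–Martin periodinane, NaHCO3, CH2Cl2, 0 °C; then aq. oxalic acid, THF, 0 °C
Reagents that add atoms: water O
Why: Dess–Martin oxidation of the allylic alcohol gives the vinyl β-keto ester, and mild aqueous acid hydrolyses the enol ether to the methyl ketone while the hindered tertiary TES ether should survive.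

Step 16
Reactants: 26 (vinyl β-keto ester methyl ketone)
Product: 27 methyl (2E,5S)-5-{[(1R)-4-bromo-5,5-dimethyl-1-(triethylsilyloxy)cyclohex-3-en-1-yl]methyl}-7-oxo-2-[1-(trifluoromethanesulfonyloxy)prop-2-en-1-ylidene]octanoate
Conditions: KHMDS (1.05 equiv), 18-crown-6, THF, −78 °C; then PhNTf2
Reagents that add atoms: N-phenylbis(trifluoromethanesulfonimide) O=S(=O)(N(c1ccccc1)S(=O)(=O)C(F)(F)F)C(F)(F)F
Why: O-triflation of the β-keto ester enolate under non-chelating conditions should give the (E)-enol triflate (OTf trans to CO2Me, so the ester is cis to the vinyl group); the far less acidic methyl ketone is not enolized.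

Step 17
Reactants: 27 (dienyl triflate methyl ketone)
Product: 28 methyl (2E,5S,6Z)-5-{[(1R)-4-bromo-5,5-dimethyl-1-(triethylsilyloxy)cyclohex-3-en-1-yl]methyl}-2-[1-(trifluoromethanesulfonyloxy)prop-2-en-1-ylidene]-7-(trimethylsilyloxy)oct-6-enoate
Conditions: TMSI, (Me3Si)2NH, CH2Cl2/pentane, −20 °C → rt
Reagents that add atoms: iodotrimethylsilane C[Si](C)(C)I
Why: Silyl enol ether formation under equilibrating conditions favours the more substituted enol ether with (Z) geometry (O cis to the chain), which is the dienophile needed.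

Step 18
Reactants: 28 (triene)
Product: 29 methyl (3S,3aS,4R,7aR)-3-{[(1R)-4-bromo-5,5-dimethyl-1-(triethylsilyloxy)cyclohex-3-en-1-yl]methyl}-4-methyl-7-(trifluoromethanesulfonyloxy)-4-(trimethylsilyloxy)-1,2,3,3a,4,5-hexahydro-7aH-indene-7a-carboxylate (trans ring fusion, C4–OSi cis to CO2Me)
Conditions: PhMe (0.005 M), BHT, N,O-bis(trimethylsilyl)acetamide (0.2 equiv), 170 °C, sealed tube
Reagents that add atoms: none
Why: Thermal, concerted but asynchronous [4π+2π] cycloaddition of a 1,3,8-nonatriene: the s-cis diene C5=C6–C7(OTf)=C7a adds suprafacially across the C3a=C4 silyl enol ether, the closest known type being intramolecular Diels–Alder reactions of nonatrienes that carry a bulky steric directing substituent (Br, SiMe3) on the diene carbon next to the tethered terminus. The cyclohexene closes by the cycloaddition itself (both new σ-bonds, C4–C5 and C3a–C7a), and the cyclopentane closes in the fused mode through C3a–C7a, the three-carbon tether C1–C3 becoming the five-membered ring. C7a and C3a: the (E)-diene holds CO2Me inside and the tether outside, and the anti (tether-exo) transition state gives the trans fusion because the syn alternative would push C3 and its branch against the C7 triflate. C4: the (Z)-enol ether puts OSiMe3 exo, hence cis to the C7a ester and ready for lactonization. The π-face is set by the existing C3 centre, since A(1,3) strain with the cis-OSiMe3 keeps C3–H in the enol ether plane and the diene adds anti to the CH2–cyclohexenyl branch. The step needs regio-, anti/syn and facial selectivity: the short tether fixes the regiochemistry against the electronic preference, the ester (no C–H) cis to the vinyl group excludes a 1,5-H shift, and dilution, BHT and the silylating scavenger guard against polymerization and desilylation.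

Step 19
Reactants: 29 (cycloadduct)
Product: 31 4,7a-lactone of (3S,3aS,4R,7aR)-3-{[(1R)-4-bromo-1-hydroxy-5,5-dimethylcyclohex-3-en-1-yl]methyl}-4-hydroxy-4-methyl-7-(trifluoromethanesulfonyloxy)-1,2,3,3a,4,5-hexahydro-7aH-indene-7a-carboxylic acid, via desilylated diol ester 30 (not isolated)
Conditions: HF·pyridine, pyridine, THF, 0 °C → rt; then DBU (cat.), PhMe, 60 °C
Reagents that add atoms: none
Why: Fluoride removes both silyl ethers, and the C4 tertiary alcohol, 1,3-diaxial to the C7a ester, closes the γ-lactone by base-catalysed transesterification; the alkenyl triflate and bromide are inert to HF·pyridine and DBU.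

Step 20
Reactants: 31 (lactone alkenyl triflate)
Product: 32 4,7a-lactone of (3S,3aS,4R,7aS)-7-bromo-3-{[(1R)-4-bromo-1-hydroxy-5,5-dimethylcyclohex-3-en-1-yl]methyl}-4-hydroxy-4-methyl-1,2,3,3a,4,5-hexahydro-7aH-indene-7a-carboxylic acid
Conditions: Ni(OAc)2·4H2O (10 mol%), 1,5-cyclooctadiene, Zn (cat.), LiBr, DMA/THF, rt
Reagents that add atoms: lithium bromide [Li+].[Br-]
Why: Nickel-catalysed conversion of an enol triflate into the alkenyl bromide (oxidative addition, triflate/bromide exchange, reductive elimination); the ring A alkenyl bromide can only exchange degenerately.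

Step 21
Reactants: 32 (bis(alkenyl bromide))
Product: 33 CNP0282702.2, the 4,7a-lactone of (3S,3aS,4R,7S,7aS)-7-bromo-3-{[(1S,4S)-4-bromo-1-hydroxy-3,3-dimethylcyclohexyl]methyl}-4-hydroxy-4-methyloctahydro-1H-indene-7a-carboxylic acid
Conditions: Mn(dpm)3 (cat.), PhSiH3, t-BuOOH, i-PrOH, rt
Reagents that add atoms: none
Why: Metal-hydride HAT hydrogenation of alkenyl bromides to alkyl bromides: H• adds to each CH terminus to give an α-bromo radical, and the second hydrogen should arrive axially (anti to the axial C7a carbonyl in the core, anti to the axial methyl in ring A), leaving both bromines equatorial, i.e. (7S) and ring A (4S) cis to the axial OH.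

**Compound list**

1 | 5-bromo-2-methylpent-2-ene | CC(C)=CCCBr | starting material
2 | prop-2-yn-1-ol | C#CCO | starting material
3 | (4-methylpent-3-en-1-yl)magnesium bromide | CC(C)=CCC[Mg]Br | intermediate
4 | 6-methyl-2-methylidenehept-5-en-1-ol | CC(C)=CCCC(=C)CO | intermediate
5 | 2-{2-[(2R)-3,3-dimethyloxiran-2-yl]ethyl}prop-2-en-1-ol | OCC(=C)CC[C@H]1OC1(C)C | intermediate
6 | 2-{2-[(2R)-3,3-dimethyloxiran-2-yl]ethyl}prop-2-en-1-yl methanesulfonate | CS(=O)(=O)OCC(=C)CC[C@H]1OC1(C)C | intermediate
7 | (3R)-3-[3-(bromomethyl)but-3-en-1-yl]-2,2-dimethyloxirane | BrCC(=C)CC[C@H]1OC1(C)C | intermediate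
8 | (4R)-4-benzyl-1,3-oxazolidin-2-one | O=C1N[C@H](Cc2ccccc2)CO1 | starting material
9 | 6-methoxy-6-oxohexanoic acid (monomethyl adipate) | COC(=O)CCCCC(=O)O | starting material
10 | 6-methoxy-6-oxohexanoic pivalic anhydride | COC(=O)CCCCC(=O)OC(=O)C(C)(C)C | intermediate
11 | methyl 6-[(4R)-4-benzyl-2-oxo-1,3-oxazolidin-3-yl]-6-oxohexanoate | COC(=O)CCCCC(=O)N1[C@H](Cc2ccccc2)COC1=O | intermediate
12 | methyl (5S)-5-[(4R)-4-benzyl-2-oxo-1,3-oxazolidine-3-carbonyl]-9-[(2R)-3,3-dimethyloxiran-2-yl]-7-methylidenenonanoate | COC(=O)CCC[C@@H](CC(=C)CC[C@H]1OC1(C)C)C(=O)N1[C@H](Cc2ccccc2)COC1=O | intermediate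
13 | (2S)-2-{4-[(2R)-3,3-dimethyloxiran-2-yl]-2-methylidenebutyl}-6-methoxy-6-oxohexanoic acid | COC(=O)CCC[C@@H](CC(=C)CC[C@H]1OC1(C)C)C(=O)O | intermediate
14 | methyl 4-[(3S,5S,8R)-8-hydroxy-7,7-dimethyl-2-oxo-1-oxaspiro[4.5]decan-3-yl]butanoate | CC1(C)C[C@@](O2)(C[C@H](CCCC(=O)OC)C2=O)CC[C@H]1O | intermediate
15 | methyl 4-[(3S,5S)-7,7-dimethyl-2,8-dioxo-1-oxaspiro[4.5]decan-3-yl]butanoate | CC1(C)C[C@@](O2)(C[C@H](CCCC(=O)OC)C2=O)CCC1=O | intermediate
16 | methyl 4-[(3S,5R)-8-bromo-7,7-dimethyl-2-oxo-1-oxaspiro[4.5]dec-8-en-3-yl]butanoate | CC1(C)C[C@@](O2)(C[C@H](CCCC(=O)OC)C2=O)CC=C1Br | intermediate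
17 | methyl 4-[(3S,5R)-8-bromo-2-hydroxy-7,7-dimethyl-1-oxaspiro[4.5]dec-8-en-3-yl]butanoate (lactol) | CC1(C)C[C@@](O2)(C[C@H](CCCC(=O)OC)C2O)CC=C1Br | intermediate
18 | triphenylphosphane | c1ccc(cc1)P(c1ccccc1)c1ccccc1 | starting material
19 | 1-chloro-1-ethoxyethane | CCOC(C)Cl | starting material
20 | (1-ethoxyethyl)triphenylphosphonium chloride | CCOC(C)[P+](c1ccccc1)(c1ccccc1)c1ccccc1.[Cl-] | intermediate
21 | methyl (5S)-5-{[(1R)-4-bromo-1-hydroxy-5,5-dimethylcyclohex-3-en-1-yl]methyl}-7-ethoxyoct-6-enoate (E/Z) | CC1(C)C[C@@](O)(C[C@H](CCCC(=O)OC)C=C(C)OCC)CC=C1Br | intermediate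
22 | triethylsilyl ether of 21 | CC1(C)C[C@@](O[Si](CC)(CC)CC)(C[C@H](CCCC(=O)OC)C=C(C)OCC)CC=C1Br | intermediate
23 | prop-2-enal (acrolein) | C=CC=O | starting material
24 | aldol adduct: 2-(1-hydroxyprop-2-en-1-yl) derivative of 22 (diastereomers) | CC1(C)C[C@@](O[Si](CC)(CC)CC)(C[C@H](CCC(C(O)C=C)C(=O)OC)C=C(C)OCC)CC=C1Br | intermediate
25 | 2-(prop-2-enoyl) derivative of 22 (vinyl β-keto ester, enol ether intact) | CC1(C)C[C@@](O[Si](CC)(CC)CC)(C[C@H](CCC(C(=O)C=C)C(=O)OC)C=C(C)OCC)CC=C1Br | intermediate
26 | methyl (5S)-5-{[(1R)-4-bromo-5,5-dimethyl-1-(triethylsilyloxy)cyclohex-3-en-1-yl]methyl}-7-oxo-2-(prop-2-enoyl)octanoate | CC1(C)C[C@@](O[Si](CC)(CC)CC)(C[C@H](CCC(C(=O)C=C)C(=O)OC)CC(C)=O)CC=C1Br | intermediate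
27 | (2E)-enol triflate of 26: methyl (2E,5S)-…-7-oxo-2-[1-(trifluoromethanesulfonyloxy)prop-2-en-1-ylidene]octanoate | CC1(C)C[C@@](O[Si](CC)(CC)CC)(C[C@H](CC/C(C(=O)OC)=C(/C=C)OS(=O)(=O)C(F)(F)F)CC(C)=O)CC=C1Br | intermediate
28 | (6Z)-trimethylsilyl enol ether of 27 (the 1,3,8-nonatriene) | CC1(C)C[C@@](O[Si](CC)(CC)CC)(C[C@H](CC/C(C(=O)OC)=C(/C=C)OS(=O)(=O)C(F)(F)F)/C=C(/C)O[Si](C)(C)C)CC=C1Br | intermediate
29 | methyl (3S,3aS,4R,7aR)-3-{[(1R)-4-bromo-5,5-dimethyl-1-(triethylsilyloxy)cyclohex-3-en-1-yl]methyl}-4-methyl-7-(triflyloxy)-4-(trimethylsilyloxy)-1,2,3,3a,4,5-hexahydro-7aH-indene-7a-carboxylate | CC1(C)C[C@@](O[Si](CC)(CC)CC)(C[C@@H]2CC[C@]3(C(=O)OC)C(OS(=O)(=O)C(F)(F)F)=CC[C@@](C)(O[Si](C)(C)C)[C@@H]23)CC=C1Br | intermediate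
30 | bis-desilylated 29 (C4–OH, ring A OH, methyl ester) | CC1(C)C[C@@](O)(C[C@@H]2CC[C@]3(C(=O)OC)C(OS(=O)(=O)C(F)(F)F)=CC[C@@](C)(O)[C@@H]23)CC=C1Br | intermediate
31 | 4,7a-lactone with C7 alkenyl triflate and ring A alkenyl bromide | CC1(C)C[C@@](O)(C[C@@H]2CC[C@]34C(=O)O[C@](C)(CC=C3OS(=O)(=O)C(F)(F)F)[C@@H]24)CC=C1Br | intermediate
32 | 4,7a-lactone with C7 and ring A alkenyl bromides | CC1(C)C[C@@](O)(C[C@@H]2CC[C@]34C(=O)O[C@](C)(CC=C3Br)[C@@H]24)CC=C1Br | intermediate
33 | CNP0282702.2 | CC1(C)C[C@@](O)(C[C@@H]2CC[C@]34C(=O)O[C@](C)(CC[C@@H]3Br)[C@@H]24)CC[C@@H]1Br | target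

**Count and risks**

Total steps: 21. Longest linear sequence: 19 (steps 1–3, 5–10, 12–21).

Steps most likely to fail:

1. Step 18. The cycloaddition joins two fully substituted termini of polarity-mismatched partners and may be slower than desilylation or decomposition; the syn transition state may also compete and give cis-fused material that cannot lactonize. Fallback, setting out from 26 and returning at 31: form the two ring bonds one after the other by redox umpolung instead of a cycloaddition. Compound 26 is converted with TMSOTf/Et3N into the bis(trimethylsilyl enol ether) F1. Oxidative enol ether coupling (CAN, NaHCO3, MeCN, −20 °C) joins the two α-carbons (C3a–C7a) to give the cyclopentane 1,4-diketone F2. SmI2 (THF/MeOH, −78 °C) then couples the enone β-carbon with the methyl ketone carbonyl (C4–C5, ketyl–enone reductive cyclization), and the samarium alkoxide lactonizes onto the ester to give the keto lactone F3. KHMDS/PhNTf2 gives the enol triflate F4 (only one enolizable side), and HF·pyridine removes the TES group to reach 31.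

2. Step 16. O-sulfonylation may run through the chelated enolate and give the (Z)-triflate or a mixture; with the tether inside the diene the anti transition state is out of reach. Fallback, setting out from 22 and returning at 27: fix the geometry in a ring. Aldol addition of the enolate of 22 (LDA) to 3-(oxan-2-yloxy)propanal gives the adduct F5, and Dess–Martin oxidation gives the β-keto ester F6. PPTS/MeOH followed by aqueous acid removes the THP group, hydrolyses the enol ether and closes the δ-lactone to the 3-substituted oxane-2,4-dione F7. Tf2O/Et3N gives the cyclic enol triflate F8, in which the carboxyl carbon and C5 are necessarily cis. Base-induced eliminative ring opening (KOt-Bu, THF, −78 °C) gives the dienoic acid F9 with the carboxyl cis to the new vinyl group, and TMSCHN2 gives 27.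

3. Step 17. Enolization of the methyl ketone may be poorly selective (terminal regioisomer, E isomer), which lowers the share of productive dienophile. Fallback, setting out from 25 and returning at 31: keep the regiodefined Wittig-derived ethyl enol ether as the dienophile. Compound 25, isolated by omitting the acid stage of step 15, is triflated as in step 16 to the dienyl triflate enol ether F10. Heating as in step 18 gives the C4 ethyl ethers F11; either enol ether geometry exerts the same A(1,3) control, so both C4 epimers should share the correct C3/C3a/C7a configuration. TMSI (CH2Cl2, −40 → 0 °C) ionizes the tertiary ether, the neighbouring ester captures the cation from its own face and loses MeI, so both epimers converge on the lactone; aqueous HF work-up removes TES and gives 31.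

**Further compounds**

F1 | step 18 | bis(trimethylsilyl enol ether) of 26 | CC1(C)C[C@@](O[Si](CC)(CC)CC)(C[C@H](CCC(C(=O)OC)=C(O[Si](C)(C)C)C=C)C=C(C)O[Si](C)(C)C)CC=C1Br
F2 | step 18 | methyl 2-acetyl-3-{[(1R)-4-bromo-5,5-dimethyl-1-(triethylsilyloxy)cyclohex-3-en-1-yl]methyl}-1-(prop-2-enoyl)cyclopentane-1-carboxylate | CC1(C)C[C@@](O[Si](CC)(CC)CC)(C[C@@H]2CC[C@](C(=O)OC)(C(=O)C=C)[C@H]2C(C)=O)CC=C1Br
F3 | step 18 | 7-oxo 4,7a-lactone (C6 saturated), ring A triethylsilyl ether | CC1(C)C[C@@](O[Si](CC)(CC)CC)(C[C@@H]2CC[C@]34C(=O)O[C@](C)(CCC3=O)[C@@H]24)CC=C1Br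
F4 | step 18 | ring A triethylsilyl ether of 31 | CC1(C)C[C@@](O[Si](CC)(CC)CC)(C[C@@H]2CC[C@]34C(=O)O[C@](C)(CC=C3OS(=O)(=O)C(F)(F)F)[C@@H]24)CC=C1Br
F5 | step 16 | aldol adduct of 22 with 3-(oxan-2-yloxy)propanal | CC1(C)C[C@@](O[Si](CC)(CC)CC)(C[C@H](CCC(C(O)CCOC2CCCCO2)C(=O)OC)C=C(C)OCC)CC=C1Br
F6 | step 16 | β-keto ester from F5 | CC1(C)C[C@@](O[Si](CC)(CC)CC)(C[C@H](CCC(C(=O)CCOC2CCCCO2)C(=O)OC)C=C(C)OCC)CC=C1Br
F7 | step 16 | 3-substituted oxane-2,4-dione with methyl ketone arm | CC1(C)C[C@@](O[Si](CC)(CC)CC)(C[C@H](CCC2C(=O)CCOC2=O)CC(C)=O)CC=C1Br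
F8 | step 16 | 3-substituted 4-(trifluoromethanesulfonyloxy)-5,6-dihydro-2H-pyran-2-one | CC1(C)C[C@@](O[Si](CC)(CC)CC)(C[C@H](CCC2=C(OS(=O)(=O)C(F)(F)F)CCOC2=O)CC(C)=O)CC=C1Br
F9 | step 16 | free acid corresponding to 27 | CC1(C)C[C@@](O[Si](CC)(CC)CC)(C[C@H](CC/C(C(=O)O)=C(/C=C)OS(=O)(=O)C(F)(F)F)CC(C)=O)CC=C1Br
F10 | step 17 | ethyl enol ether analogue of 28 (E/Z) | CC1(C)C[C@@](O[Si](CC)(CC)CC)(C[C@H](CC/C(C(=O)OC)=C(/C=C)OS(=O)(=O)C(F)(F)F)C=C(C)OCC)CC=C1Br
F11 | step 17 | C4 ethyl ether analogue of 29 (both C4 epimers) | CC1(C)C[C@@](O[Si](CC)(CC)CC)(C[C@@H]2CC[C@]3(C(=O)OC)C(OS(=O)(=O)C(F)(F)F)=CCC(C)(OCC)[C@@H]23)CC=C1Br
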